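**Plan**

1. Numbering: ring C1 (CHO), C2 (OH), C3 (H), C4 (OMe), C5 (OH), C6 (side chain); chain C1′ (ArCH2), C2′ (CHOAc). The ring has oxygen at C2 and C4 and carbon substituents at C1 and C6, the pattern of a folded β-polyketone, so it can be opened at C1–C6 to a chain whose C1/C2 end is a 1,3-dioxin-4-one.
2. Retrosynthetic cuts, in order: functional-group changes (C5–O benzyl, C1 aldehyde ← thioester ← dioxinone, C2′ acetate ← silyl ether, C4–O methyl); ring bond C1–C6 (aldol); chain bond C5–C6 (Claisen); chain bond C3–C4 (acylation of the dioxinone methyl group).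
3. Forward: C3–C4 is joined first (dioxinone dienolate + benzyloxyacetyl chloride), then C5–C6 (keto-dioxinone dianion + Weinreb amide of the C14 acid); the only ring, the benzene ring, then closes at C1–C6.
4. After ring closure: O-methylation at C4, silyl-to-acetyl exchange at C2′, dioxinone → thioester → aldehyde at C1, debenzylation at C5.
5. Stereochemistry: C2′ (R) is C3 of (R)-3-hydroxytetradecanoic acid; no bond to this carbon is made or broken anywhere.

Key step: step 5

Assumption: the benzyloxy-bearing carbon of the open-chain key-step precursor is carried as a mixture of epimers and keto–enol tautomers, which should not matter because this carbon becomes aromatic C5.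

**Route**

Step 1
Reactants: 1 (R)-3-hydroxytetradecanoic acid
Product: 2 (R)-3-hydroxy-N-methoxy-N-methyltetradecanamide
Conditions: MeNH(OMe)·HCl, EDC·HCl, HOBt, iPr2NEt, CH2Cl2, 0 °C → rt
Reagents that add atoms: N,O-dimethylhydroxylamine hydrochloride, CNOC.Cl
Why: Carbodiimide/HOBt amide coupling, in which the amine should outcompete the secondary hydroxyl for the active ester and the C3 stereocentre takes no part.

Step 2
Reactants: 2 (R)-3-hydroxy-N-methoxy-N-methyltetradecanamide
Product: 3 (R)-3-(tert-butyldimethylsilyloxy)-N-methoxy-N-methyltetradecanamide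
Conditions: TBSCl, imidazole, DMF, rt
Reagents that add atoms: tert-butyldimethylsilyl chloride, CC(C)(C)[Si](C)(C)Cl
Why: Imidazole-promoted silylation of a secondary alcohol, which turns the β-oxygen into a poor leaving group for the enolate steps that follow.

Step 3
Reactants: 4 2,2,6-trimethyl-4H-1,3-dioxin-4-one; 5 benzyloxyacetyl chloride
Product: 7 6-[3-(benzyloxy)-2-oxopropyl]-2,2-dimethyl-4H-1,3-dioxin-4-one, via lithium dioxinone dienolate 6 (not isolated)
Conditions: LiHMDS (2 equiv), 4 (2 equiv), THF, −78 °C; then 5 (1 equiv), −78 °C; aq. NH4Cl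
Reagents that add atoms: none
Why: Vinylogous Claisen acylation, in which γ-deprotonation of the 6-methyl group gives the cross-conjugated dienolate that acid chlorides acylate at the exocyclic carbon, the second equivalent of dienolate taking up the more acidic proton of the product so that it is not acylated twice.

Step 4
Reactants: 7 6-[3-(benzyloxy)-2-oxopropyl]-2,2-dimethyl-4H-1,3-dioxin-4-one; 3 (R)-3-(tert-butyldimethylsilyloxy)-N-methoxy-N-methyltetradecanamide
Product: 10 6-[(6R)-3-(benzyloxy)-6-(tert-butyldimethylsilyloxy)-2,4-dioxoheptadecyl]-2,2-dimethyl-4H-1,3-dioxin-4-one, via dilithium keto-dioxinone dianion 8 (not isolated), via lithium hemiaminal adduct 9 (not isolated)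
Conditions: LDA (2.2 equiv), THF, −78 °C; then 3, −78 → −20 °C; aq. NH4Cl
Reagents that add atoms: none
Why: Claisen-type C-acylation of a 1,3-dicarbonyl dianion by a Weinreb amide, in which the second deprotonation can only occur at the benzyloxymethylene, this last-formed terminus is the nucleophile, and the chelated adduct 9 holds the new ketone masked until the quench so that it meets no excess enolate.

Step 5
Reactants: 10 6-[(6R)-3-(benzyloxy)-6-(tert-butyldimethylsilyloxy)-2,4-dioxoheptadecyl]-2,2-dimethyl-4H-1,3-dioxin-4-one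
Product: 12 6-(benzyloxy)-7-hydroxy-2,2-dimethyl-5-[(2R)-2-(tert-butyldimethylsilyloxy)tridecyl]-4H-1,3-benzodioxin-4-one, via cyclic aldol adduct 11 (not isolated)
Conditions: Et3N (5 equiv), CH2Cl2, rt
Reagents that add atoms: none
Why: Triethylamine should reversibly deprotonate the methylene between the dioxinone and the C4 ketone to give an extended dienolate whose dioxinone α-carbon (future C1) adds to the side-chain ketone (future C6), forming the C1–C6 bond in 11; E1cB loss of water across C1–C6 and enolization of the C4 ketone through the C5–H then give the benzene ring. The closest known reaction is the biomimetic aldol cycloaromatization of diketo-dioxinones to isopropylidene-protected resorcylates, applied here to a substrate that carries a benzyloxy group on the carbon between the two ketones. The single ring closes in the 6-(enolexo)-exo-trig mode. No stereocentre is created, and C2′ should stay intact because a silyloxide is a poor leaving group for E1cB loss under a tertiary amine and is no longer β to a ketone once the ring is aromatic. The step needs regioselective C-cyclization: every other aldol pairing would give a four-membered ring, and the one six-membered alternative, Claisen attack of the C5 enolate on the dioxinone carbonyl, meets a poorly electrophilic vinylogous ester and would give a quaternary C5 that cannot aromatize. The mildly basic aprotic medium should also disfavour the acid-promoted O-cyclization to a 4-pyranone.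

Step 6
Reactants: 12 6-(benzyloxy)-7-hydroxy-2,2-dimethyl-5-[(2R)-2-(tert-butyldimethylsilyloxy)tridecyl]-4H-1,3-benzodioxin-4-one
Product: 13 6-(benzyloxy)-7-methoxy-2,2-dimethyl-5-[(2R)-2-(tert-butyldimethylsilyloxy)tridecyl]-4H-1,3-benzodioxin-4-one
Conditions: MeI, K2CO3, acetone, 40 °C
Reagents that add atoms: iodomethane, CI
Why: Williamson etherification of the only free phenol (C4–OH), the C2 oxygen being locked in the acetonide and the C5 oxygen benzylated.

Step 7
Reactants: 13 6-(benzyloxy)-7-methoxy-2,2-dimethyl-5-[(2R)-2-(tert-butyldimethylsilyloxy)tridecyl]-4H-1,3-benzodioxin-4-one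
Product: 14 (2R)-1-[6-(benzyloxy)-7-methoxy-2,2-dimethyl-4-oxo-4H-1,3-benzodioxin-5-yl]tridecan-2-yl acetate
Conditions: Ac2O, Cu(OTf)2 (5 mol %), CH2Cl2, 0 °C → rt
Reagents that add atoms: acetic anhydride, CC(=O)OC(C)=O
Why: Lewis-acid-catalysed acylative cleavage of a silyl ether (direct silyl ether to acetate exchange), in which the ether oxygen is acetylated and silicon then leaves, so that no free C2′ hydroxyl able to lactonize onto the dioxinone carbonyl is released and, since only the O–Si bond breaks, the (R) configuration is retained.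

Step 8
Reactants: 14 (2R)-1-[6-(benzyloxy)-7-methoxy-2,2-dimethyl-4-oxo-4H-1,3-benzodioxin-5-yl]tridecan-2-yl acetate
Product: 15 S-ethyl 2-[(2R)-2-acetoxytridecyl]-3-(benzyloxy)-6-hydroxy-4-methoxybenzenecarbothioate
Conditions: NaSEt (1.5 equiv), THF–DMF, 0 °C → rt; aq. NH4Cl
Reagents that add atoms: sodium ethanethiolate, CC[S-].[Na+]
Why: Transthioesterification of an activated ester, in which the thiolate adds to the dioxinone carbonyl and the ring oxygen leaves as a hemiketal alkoxide that sheds acetone to a phenoxide less basic than the thiolate, which should make the opening irreversible, whereas cleavage of the alkyl acetate would require a far more basic alkoxide to leave.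

Step 9
Reactants: 15 S-ethyl 2-[(2R)-2-acetoxytridecyl]-3-(benzyloxy)-6-hydroxy-4-methoxybenzenecarbothioate
Product: 16 (2R)-1-[2-(benzyloxy)-6-formyl-5-hydroxy-3-methoxyphenyl]tridecan-2-yl acetate
Conditions: Et3SiH, 10% Pd/C, acetone, rt
Reagents that add atoms: none
Why: Fukuyama reduction, in which palladium inserts into the C–S bond and the silane delivers hydride to give the aldehyde, conditions that should leave the acetate, the aryl benzyl ether and the phenol untouched and do not reduce the aldehyde further.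

Step 10
Reactants: 16 (2R)-1-[2-(benzyloxy)-6-formyl-5-hydroxy-3-methoxyphenyl]tridecan-2-yl acetate
Product: 17 (2R)-1-(2-formyl-3,6-dihydroxy-5-methoxyphenyl)tridecan-2-yl acetate (CNP0112378.1)
Conditions: BCl3, pentamethylbenzene, CH2Cl2, −78 °C, argon; aq. NaHCO3
Reagents that add atoms: none
Why: Lewis-acid O-debenzylation with a non-basic cation scavenger, in which BCl3 activates the aryl benzyl ether and pentamethylbenzene traps the benzyl cation by Friedel–Crafts alkylation, the low temperature being expected to spare the acetate, the methyl ether and the aldehyde.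

**Compound list**

1 | (R)-3-hydroxytetradecanoic acid | CCCCCCCCCCC[C@H](CC(=O)O)O | starting material
2 | (R)-3-hydroxy-N-methoxy-N-methyltetradecanamide | CCCCCCCCCCC[C@H](CC(=O)N(C)OC)O | intermediate
3 | (R)-3-(tert-butyldimethylsilyloxy)-N-methoxy-N-methyltetradecanamide | CCCCCCCCCCC[C@H](CC(=O)N(C)OC)O[Si](C)(C)C(C)(C)C | intermediate
4 | 2,2,6-trimethyl-4H-1,3-dioxin-4-one | CC1=CC(=O)OC(C)(C)O1 | starting material
5 | benzyloxyacetyl chloride | O=C(Cl)COCc1ccccc1 | starting material
6 | lithium dienolate of 4 (4-lithiooxy-2,2-dimethyl-6-methylidene-1,3-dioxine; not isolated) | C=C1C=C(O[Li])OC(C)(C)O1 | intermediate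
7 | 6-[3-(benzyloxy)-2-oxopropyl]-2,2-dimethyl-4H-1,3-dioxin-4-one | O=C(COCc1ccccc1)CC1=CC(=O)OC(C)(C)O1 | intermediate
8 | dilithium dianion of 7 (not isolated) | [Li]OC(=COCc1ccccc1)C=C1C=C(O[Li])OC(C)(C)O1 | intermediate
9 | lithium hemiaminal adduct of 8 and 3 (not isolated; new sp3 centres as mixtures) | CCCCCCCCCCC[C@H](CC(O[Li])(N(C)OC)C(OCc1ccccc1)C(=O)C=C1C=C(O[Li])OC(C)(C)O1)O[Si](C)(C)C(C)(C)C | intermediate
10 | 6-[(6R)-3-(benzyloxy)-6-(tert-butyldimethylsilyloxy)-2,4-dioxoheptadecyl]-2,2-dimethyl-4H-1,3-dioxin-4-one (C3 epimers, keto–enol mixture) | CCCCCCCCCCC[C@H](CC(=O)C(OCc1ccccc1)C(=O)CC1=CC(=O)OC(C)(C)O1)O[Si](C)(C)C(C)(C)C | intermediate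
11 | 6-(benzyloxy)-5-hydroxy-2,2-dimethyl-5-[(2R)-2-(tert-butyldimethylsilyloxy)tridecyl]-4a,5-dihydro-4H-1,3-benzodioxine-4,7(6H)-dione (aldol adduct, not isolated) | CCCCCCCCCCC[C@H](CC1(O)C(OCc2ccccc2)C(=O)C=C2OC(C)(C)OC(=O)C12)O[Si](C)(C)C(C)(C)C | intermediate
12 | 6-(benzyloxy)-7-hydroxy-2,2-dimethyl-5-[(2R)-2-(tert-butyldimethylsilyloxy)tridecyl]-4H-1,3-benzodioxin-4-one | CCCCCCCCCCC[C@H](Cc1c(OCc2ccccc2)c(O)cc2OC(C)(C)OC(=O)c12)O[Si](C)(C)C(C)(C)C | intermediate
13 | 6-(benzyloxy)-7-methoxy-2,2-dimethyl-5-[(2R)-2-(tert-butyldimethylsilyloxy)tridecyl]-4H-1,3-benzodioxin-4-one | CCCCCCCCCCC[C@H](Cc1c(OCc2ccccc2)c(OC)cc2OC(C)(C)OC(=O)c12)O[Si](C)(C)C(C)(C)C | intermediate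
14 | (2R)-1-[6-(benzyloxy)-7-methoxy-2,2-dimethyl-4-oxo-4H-1,3-benzodioxin-5-yl]tridecan-2-yl acetate | CCCCCCCCCCC[C@H](Cc1c(OCc2ccccc2)c(OC)cc2OC(C)(C)OC(=O)c12)OC(C)=O | intermediate
15 | S-ethyl 2-[(2R)-2-acetoxytridecyl]-3-(benzyloxy)-6-hydroxy-4-methoxybenzenecarbothioate | CCCCCCCCCCC[C@H](Cc1c(OCc2ccccc2)c(OC)cc(O)c1C(=O)SCC)OC(C)=O | intermediate
16 | (2R)-1-[2-(benzyloxy)-6-formyl-5-hydroxy-3-methoxyphenyl]tridecan-2-yl acetate | CCCCCCCCCCC[C@H](Cc1c(OCc2ccccc2)c(OC)cc(O)c1C=O)OC(C)=O | intermediate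
17 | (2R)-1-(2-formyl-3,6-dihydroxy-5-methoxyphenyl)tridecan-2-yl acetate (CNP0112378.1) | CCCCCCCCCCC[C@H](Cc1c(O)c(OC)cc(O)c1C=O)OC(C)=O | target

**Step count and risks**

Total steps: 10. Longest linear sequence: 9 steps (1 → 2 → 3 → 10 → 12 → 13 → 14 → 15 → 16 → 17); the branch from 4 and 5 runs 8 steps.

Risk 1, step 7. While silicon is being exchanged, the C2′ oxygen may close onto the dioxinone carbonyl (six-membered lactone, loss of acetone) faster than it is acetylated, or the hindered silyl ether may be converted too slowly. The fallback removes the electrophilic carbonyl before the alcohol is freed. It sets out from 13: LiAlH4 (THF, 0 °C) should reduce the dioxinone to the salicyl alcohol 4-(benzyloxy)-2-(hydroxymethyl)-5-methoxy-3-[(2R)-2-(tert-butyldimethylsilyloxy)tridecyl]phenol F1. 2,2-Dimethoxypropane with catalytic PPTS ties phenol and benzylic alcohol together as 6-(benzyloxy)-7-methoxy-2,2-dimethyl-5-[(2R)-2-(tert-butyldimethylsilyloxy)tridecyl]-4H-1,3-benzodioxine F2. TBAF in THF then gives (2R)-1-[6-(benzyloxy)-7-methoxy-2,2-dimethyl-4H-1,3-benzodioxin-5-yl]tridecan-2-ol F3, which has no acyl group to lactonize onto. Ac2O/pyridine/DMAP gives (2R)-1-[6-(benzyloxy)-7-methoxy-2,2-dimethyl-4H-1,3-benzodioxin-5-yl]tridecan-2-yl acetate F4. Aqueous acetic acid in THF removes the acetonide to give (2R)-1-[2-(benzyloxy)-5-hydroxy-6-(hydroxymethyl)-3-methoxyphenyl]tridecan-2-yl acetate F5, and activated MnO2 in CH2Cl2 oxidizes the benzylic alcohol to the aldehyde. The fallback comes back to the route at 16, so steps 8 and 9 are not needed.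

Risk 2, step 8. The thiolate may fail to add to the hindered, electron-rich dioxinone carbonyl at a temperature at which the side-chain acetate still resists acyl transfer to thiolate or to the liberated phenoxide. The fallback makes the thioester before the acetate exists, with an aluminium thiolate. It sets out from 13: Me2AlSEt (from AlMe3 and EtSH, CH2Cl2, 0 °C → rt) should open the dioxinone to S-ethyl 3-(benzyloxy)-6-hydroxy-4-methoxy-2-[(2R)-2-(tert-butyldimethylsilyloxy)tridecyl]benzenecarbothioate F6. Ac2O with catalytic TMSOTf then exchanges silyl for acetyl and caps the phenol, giving S-ethyl 6-acetoxy-2-[(2R)-2-acetoxytridecyl]-3-(benzyloxy)-4-methoxybenzenecarbothioate F7. Fukuyama reduction (Et3SiH, Pd/C, acetone) gives (2R)-1-[5-acetoxy-2-(benzyloxy)-6-formyl-3-methoxyphenyl]tridecan-2-yl acetate F8. Aqueous NaHCO3 in THF should hydrolyse only the aryl acetate next to the formyl group. The fallback comes back to the route at 16.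

Risk 3, step 4. Acyl transfer to the hindered, benzyloxy-substituted terminus of the dianion may be slow, so that proton transfer from the amide α-position or O-acylation takes over. The fallback replaces the acyl transfer by an aldol addition followed by oxidation. It sets out from 3 and from 7: DIBAL-H (THF, −78 °C) reduces 3 to (R)-3-(tert-butyldimethylsilyloxy)tetradecanal F9. Addition of F9 to dianion 8 (made from 7 as in step 4) at −78 °C should give 6-[(6R)-3-(benzyloxy)-4-hydroxy-6-(tert-butyldimethylsilyloxy)-2-oxoheptadecyl]-2,2-dimethyl-4H-1,3-dioxin-4-one F10 as a diastereomer mixture. Dess–Martin periodinane (CH2Cl2, NaHCO3) oxidizes the β-hydroxy ketone to the 1,3-diketone. The fallback comes back to the route at 10.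

Further compounds
F1 | step 7 | 4-(benzyloxy)-2-(hydroxymethyl)-5-methoxy-3-[(2R)-2-(tert-butyldimethylsilyloxy)tridecyl]phenol | CCCCCCCCCCC[C@H](Cc1c(OCc2ccccc2)c(OC)cc(O)c1CO)O[Si](C)(C)C(C)(C)C
F2 | step 7 | 6-(benzyloxy)-7-methoxy-2,2-dimethyl-5-[(2R)-2-(tert-butyldimethylsilyloxy)tridecyl]-4H-1,3-benzodioxine | CCCCCCCCCCC[C@H](Cc1c(OCc2ccccc2)c(OC)cc2OC(C)(C)OCc12)O[Si](C)(C)C(C)(C)C
F3 | step 7 | (2R)-1-[6-(benzyloxy)-7-methoxy-2,2-dimethyl-4H-1,3-benzodioxin-5-yl]tridecan-2-ol | CCCCCCCCCCC[C@H](Cc1c(OCc2ccccc2)c(OC)cc2OC(C)(C)OCc12)O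
F4 | step 7 | (2R)-1-[6-(benzyloxy)-7-methoxy-2,2-dimethyl-4H-1,3-benzodioxin-5-yl]tridecan-2-yl acetate | CCCCCCCCCCC[C@H](Cc1c(OCc2ccccc2)c(OC)cc2OC(C)(C)OCc12)OC(C)=O
F5 | step 7 | (2R)-1-[2-(benzyloxy)-5-hydroxy-6-(hydroxymethyl)-3-methoxyphenyl]tridecan-2-yl acetate | CCCCCCCCCCC[C@H](Cc1c(OCc2ccccc2)c(OC)cc(O)c1CO)OC(C)=O
F6 | step 8 | S-ethyl 3-(benzyloxy)-6-hydroxy-4-methoxy-2-[(2R)-2-(tert-butyldimethylsilyloxy)tridecyl]benzenecarbothioate | CCCCCCCCCCC[C@H](Cc1c(OCc2ccccc2)c(OC)cc(O)c1C(=O)SCC)O[Si](C)(C)C(C)(C)C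
F7 | step 8 | S-ethyl 6-acetoxy-2-[(2R)-2-acetoxytridecyl]-3-(benzyloxy)-4-methoxybenzenecarbothioate | CCCCCCCCCCC[C@H](Cc1c(OCc2ccccc2)c(OC)cc(OC(C)=O)c1C(=O)SCC)OC(C)=O
F8 | step 8 | (2R)-1-[5-acetoxy-2-(benzyloxy)-6-formyl-3-methoxyphenyl]tridecan-2-yl acetate | CCCCCCCCCCC[C@H](Cc1c(OCc2ccccc2)c(OC)cc(OC(C)=O)c1C=O)OC(C)=O
F9 | step 4 | (R)-3-(tert-butyldimethylsilyloxy)tetradecanal | CCCCCCCCCCC[C@H](CC=O)O[Si](C)(C)C(C)(C)C
F10 | step 4 | 6-[(6R)-3-(benzyloxy)-4-hydroxy-6-(tert-butyldimethylsilyloxy)-2-oxoheptadecyl]-2,2-dimethyl-4H-1,3-dioxin-4-one | CCCCCCCCCCC[C@H](CC(O)C(OCc1ccccc1)C(=O)CC1=CC(=O)OC(C)(C)O1)O[Si](C)(C)C(C)(C)C
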